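**Target:** CNP0225232.1, (4Z,6S,7S,8R,10R)-8-[(E)-but-2-enoyloxy]-15-hydroxy-1-oxo-3,10-epoxygermacra-2,4,11(13)-trien-12,6-olide. Germacrane numbering is used in the text: C1 furanone C=O, C10 quaternary O–C(Me), C8 crotonate carbon, C6/C7 lactone fusion, C15 CH2OH.

## Retrosynthetic overview

1. Last ring closure: the C6–C7 bond, by intramolecular Nozaki–Hiyama allylation of a (Z)-enal with a 2-(chloromethyl)enoate followed by 6,12-lactonisation. This forms the ten-membered carbocycle and the α-methylene lactone together; only the C15 silyl ether is removed afterwards.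
2. First ring: the 3(2H)-furanone, by Au(III)-catalysed 5-endo heterocyclisation/1,2-methyl shift (α-ketol type) of an acyclic tertiary α-hydroxy-α-alkynyl ketone. The shift moves C14 from C1 to C10 and transfers the carbinol configuration to C10.
3. That ketone: C8–C9 boron aldol of a methyl ketone with methyl (Z)-2-(chloromethyl)-4-oxobut-2-enoate (from a Morita–Baylis–Hillman adduct), then 8-O-crotonylation.
4. The methyl ketone: enantioselective mono-alkynylation of biacetyl (C1–C2) with a (Z)-enyne made from but-2-yne-1,4-diol (Red-Al/I2, then Negishi ethynylation for C3–C4).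
5. Ring order: furanone, then ten-membered ring and lactone in one step.

Assumption: the named antipode of Ipc2BCl (step 9) is taken to give the configuration drawn (R at C8); if a test reaction shows the opposite sense, the enantiomeric reagent is used without other change. The antipode of the amino-alcohol ligand for step 5 is chosen by a test reaction so as to give R at the tertiary carbinol.

## Route

Step 1
Reactants: 1 but-2-yne-1,4-diol
Product: 2 4-[(tert-butyldimethylsilyl)oxy]but-2-yn-1-ol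
Conditions: NaH (1.0 equiv), TBSCl (1.0 equiv), THF, 0 → 23 °C
Reagents that add atoms: tert-butyldimethylsilyl chloride, CC(C)(C)[Si](C)(C)Cl
Why: mono-O-silylation of a symmetrical diol through its mono-sodium alkoxide (Williamson-type silylation); no stereocentre is formed.

Step 2
Reactants: 2 4-[(tert-butyldimethylsilyl)oxy]but-2-yn-1-ol
Product: 4 (Z)-4-[(tert-butyldimethylsilyl)oxy]-3-iodobut-2-en-1-ol, via cyclic alkenylalanate 3 (not isolated)
Conditions: Red-Al, THF, 0 → 23 °C; then I2, THF, −78 °C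
Reagents that add atoms: iodine, II
Why: hydroxyl-directed trans-hydroalumination of the propargylic alcohol (hydride to the proximal carbon, Al to the distal one in a five-membered alanate) and iodinolysis of the C–Al bond with retention give the (Z)-vinyl iodide, with iodine on the carbon carrying CH2OTBS (future C4, C3 and C6 cis).

Step 3
Reactants: 4 (Z)-4-[(tert-butyldimethylsilyl)oxy]-3-iodobut-2-en-1-ol
Product: 5 (Z)-1-[(tert-butyldimethylsilyl)oxy]-2-iodo-4-[(triethylsilyl)oxy]but-2-ene
Conditions: TESCl, imidazole, CH2Cl2, 0 °C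
Reagents that add atoms: chlorotriethylsilane, CC[Si](Cl)(CC)CC
Why: standard silylation of the primary allylic alcohol; it distinguishes O6 (TES, removed early) from O15 (TBS, removed last) and blocks furan formation from the (Z)-enynol in the later gold step.

Step 4
Reactants: 5 (Z)-1-[(tert-butyldimethylsilyl)oxy]-2-iodo-4-[(triethylsilyl)oxy]but-2-ene; 6 ethynylmagnesium bromide
Product: 7 (E)-3-{[(tert-butyldimethylsilyl)oxy]methyl}-5-[(triethylsilyl)oxy]pent-3-en-1-yne
Conditions: 6, ZnBr2, THF, 0 °C; then 5, Pd(PPh3)4 (5 mol %), THF, 0 → 23 °C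
Reagents that add atoms: none
Why: Negishi coupling of ethynylzinc bromide with the vinyl iodide gives the terminal enyne directly with retention of alkene geometry (the E descriptor results only from the CIP priority change).

Step 5
Reactants: 7 (E)-3-{[(tert-butyldimethylsilyl)oxy]methyl}-5-[(triethylsilyl)oxy]pent-3-en-1-yne; 8 butane-2,3-dione
Product: 9 (3R,6E)-6-{[(tert-butyldimethylsilyl)oxy]methyl}-3-hydroxy-3-methyl-8-[(triethylsilyl)oxy]oct-6-en-4-yn-2-one
Conditions: Zn(OTf)2 (20 mol %), threo-2-(dimethylamino)-1-(4-nitrophenyl)-3-[(tert-butyldimethylsilyl)oxy]propan-1-ol (22 mol %, the enantiomer that furnishes 9), Et3N (30 mol %), toluene, 40 °C; alkyne added slowly to an excess of the diketone, surplus diketone evaporated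
Reagents that add atoms: none
Why: Proposed new method: catalytic enantioselective mono-alkynylation of a symmetrical, enolisable dialkyl 1,2-diketone, a 1:1 addition of the alkyne C–H across one C=O that forms the C1–C2 bond and sets the tertiary carbinol (3R) that later becomes C10; the Zn(II) amino-alkoxide forms the zinc acetylide of 7 with Et3N, biacetyl binds zinc as a five-membered s-cis chelate as an α-keto ester does, the ligand shields one face of the chelate, and the hindered α-alkoxy ketone product together with the surplus of symmetrical diketone suppresses a second addition; the closest known reaction type is the Zn(OTf)2/amino-alcohol-catalysed addition of terminal alkynes to α-keto esters and aldehydes, which has not been shown for simple enolisable 1,2-diketones.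

Step 6
Reactants: 10 methyl acrylate; 11 2,2-dimethoxyacetaldehyde
Product: 12 methyl 3-hydroxy-4,4-dimethoxy-2-methylidenebutanoate (racemic)
Conditions: DABCO (20 mol %), dioxane/H2O 1:1, 23 °C
Reagents that add atoms: none
Why: Morita–Baylis–Hillman reaction of an activated aldehyde with methyl acrylate; the carbinol centre is removed in the next step, so no stereocontrol is needed.

Step 7
Reactants: 12 methyl 3-hydroxy-4,4-dimethoxy-2-methylidenebutanoate
Product: 14 methyl (2Z)-2-(chloromethyl)-4,4-dimethoxybut-2-enoate, via allylic mesylate 13 (not isolated)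
Conditions: MsCl, Et3N, CH2Cl2, 0 °C → reflux
Reagents that add atoms: methanesulfonyl chloride, CS(=O)(=O)Cl
Why: mesylation followed by SN2' attack of chloride (conjugate addition–elimination on the acrylate) gives the thermodynamically preferred (Z)-2-(chloromethyl)enoate, with the ester trans to the acetal carbon.

Step 8
Reactants: 14 methyl (2Z)-2-(chloromethyl)-4,4-dimethoxybut-2-enoate
Product: 15 methyl (2Z)-2-(chloromethyl)-4-oxobut-2-enoate
Conditions: HCO2H/H2O, CHCl3, 0 °C (used crude)
Reagents that add atoms: water, O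
Why: acid-catalysed hydrolysis of an allylic dimethyl acetal; the trans arrangement of CHO and CO2Me prevents pseudo-acid cyclisation and the alkene geometry is kept.

Step 9
Reactants: 9 (3R,6E)-6-{[(tert-butyldimethylsilyl)oxy]methyl}-3-hydroxy-3-methyl-8-[(triethylsilyl)oxy]oct-6-en-4-yn-2-one; 15 methyl (2Z)-2-(chloromethyl)-4-oxobut-2-enoate
Product: 17 methyl (2Z,4R,7R,10E)-10-{[(tert-butyldimethylsilyl)oxy]methyl}-2-(chloromethyl)-4,7-dihydroxy-7-methyl-6-oxo-12-[(triethylsilyl)oxy]dodeca-2,10-dien-8-ynoate, via boron enolate 16 (not isolated)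
Conditions: (−)-Ipc2BCl (2.4 equiv), Et3N (3 equiv), Et2O, −78 → 0 °C; then 15, −78 → −20 °C; MeOH/pH 7 buffer, silica gel
Reagents that add atoms: none
Why: Ipc2BCl-mediated methyl-ketone boron aldol forming C8–C9: the first equivalent of borane masks the tertiary OH as a borinate, the second forms the only possible enol borinate, and reagent-controlled addition to the re face of the enal through a cyclic transition state sets C8 (4R) by 1,2-addition; the non-oxidative work-up spares the allyl chloride and acrylate.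

Step 10
Reactants: 17 methyl (2Z,4R,7R,10E)-10-{[(tert-butyldimethylsilyl)oxy]methyl}-2-(chloromethyl)-4,7-dihydroxy-7-methyl-6-oxo-12-[(triethylsilyl)oxy]dodeca-2,10-dien-8-ynoate; 18 (E)-but-2-enoyl chloride
Product: 19 methyl (2Z,4R,7R,10E)-4-[(2E)-but-2-enoyloxy]-10-{[(tert-butyldimethylsilyl)oxy]methyl}-2-(chloromethyl)-7-hydroxy-7-methyl-6-oxo-12-[(triethylsilyl)oxy]dodeca-2,10-dien-8-ynoate
Conditions: pyridine (3 equiv), CH2Cl2, −20 → 0 °C
Reagents that add atoms: none
Why: acylation of the secondary alcohol, which reacts far faster than the tertiary propargylic one; cold, weakly basic pyridine avoids β-elimination of the β-acyloxy ketone and quaternisation of the allyl chloride, and the ester removes the free OH that could add to the alkyne in the next step.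

Step 11
Reactants: 19 methyl (2Z,4R,7R,10E)-4-[(2E)-but-2-enoyloxy]-10-{[(tert-butyldimethylsilyl)oxy]methyl}-2-(chloromethyl)-7-hydroxy-7-methyl-6-oxo-12-[(triethylsilyl)oxy]dodeca-2,10-dien-8-ynoate
Product: 20 methyl (2Z,4R)-4-[(2E)-but-2-enoyloxy]-2-(chloromethyl)-5-[(2R)-5-{(2Z)-1-[(tert-butyldimethylsilyl)oxy]-4-[(triethylsilyl)oxy]but-2-en-2-yl}-2-methyl-3-oxo-2,3-dihydrofuran-2-yl]pent-2-enoate
Conditions: AuCl3 (5 mol %), 2,6-di-tert-butyl-4-methylpyridine (10 mol %), CH2Cl2, 23 °C
Reagents that add atoms: none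
Why: π-acid-catalysed domino 5-endo-dig heterocyclisation/1,2-alkyl shift of a 2-hydroxy-2-alkynyl ketone (α-ketol-type rearrangement): the ketone oxygen attacks the gold-activated alkyne at C3, the cyclic oxocarbenium ion triggers a suprafacial 1,2-shift of the methyl group from C1 to C10 on the ring face it already occupies, and protodeauration gives the 3(2H)-furanone, so the (R)-carbinol becomes (R)-C10 while the carbinol carbon becomes the C1 ketone.

Step 12
Reactants: 20 methyl (2Z,4R)-4-[(2E)-but-2-enoyloxy]-2-(chloromethyl)-5-[(2R)-5-{(2Z)-1-[(tert-butyldimethylsilyl)oxy]-4-[(triethylsilyl)oxy]but-2-en-2-yl}-2-methyl-3-oxo-2,3-dihydrofuran-2-yl]pent-2-enoate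
Product: 21 methyl (2Z,4R)-4-[(2E)-but-2-enoyloxy]-2-(chloromethyl)-5-[(2R)-5-{(2Z)-1-[(tert-butyldimethylsilyl)oxy]-4-oxobut-2-en-2-yl}-2-methyl-3-oxo-2,3-dihydrofuran-2-yl]pent-2-enoate
Conditions: (COCl)2, DMSO, CH2Cl2, −78 → −40 °C; then i-Pr2NEt, −78 → −20 °C
Reagents that add atoms: none
Why: Swern oxidation applied directly to the primary TES ether, which activated DMSO cleaves in situ while the TBS ether stays, gives the C6 aldehyde in one operation; low temperature and a hindered base keep the (Z)-enal geometry.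

Step 13
Reactants: 21 methyl (2Z,4R)-4-[(2E)-but-2-enoyloxy]-2-(chloromethyl)-5-[(2R)-5-{(2Z)-1-[(tert-butyldimethylsilyl)oxy]-4-oxobut-2-en-2-yl}-2-methyl-3-oxo-2,3-dihydrofuran-2-yl]pent-2-enoate
Product: 23 15-O-tert-butyldimethylsilyl ether of the target (4Z,6S,7S,8R,10R), via seco hydroxy ester 22 (not isolated)
Conditions: CrCl2 (10 equiv), THF, 23 °C, 2 mM (slow addition); aq. NH4Cl; PPTS (cat.), CH2Cl2
Reagents that add atoms: none
Why: intramolecular Nozaki–Hiyama 2-(alkoxycarbonyl)allylation (Barbier-type macrocyclisation) and lactonisation: the allylchromium(III) species adds through its γ-carbon C7 in a cyclic transition state to give the anti adduct (6,7-trans lactone), and the tether delivers the aldehyde to the C7 face anti to the C8 acyloxy group (H8 eclipsed), which sets 7S and with it 6S; the furanone and the (Z)-alkene pre-organise the ten-membered ring, and O8 is blocked as the crotonate so only the 6,12-lactone closes.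

Step 14
Reactants: 23 15-O-tert-butyldimethylsilyl ether of the target
Product: 24 CNP0225232.1, (4Z,6S,7S,8R,10R)-8-[(E)-but-2-enoyloxy]-15-hydroxy-1-oxo-3,10-epoxygermacra-2,4,11(13)-trien-12,6-olide
Conditions: HF·pyridine, pyridine, THF, 0 → 23 °C
Reagents that add atoms: none
Why: buffered fluoride desilylation of the primary TBS ether; the α-methylene lactone, crotonate and furanone tolerate these mildly acidic conditions and no stereocentre is touched.

## Compound list

1 | but-2-yne-1,4-diol | OCC#CCO | starting material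
2 | 4-[(tert-butyldimethylsilyl)oxy]but-2-yn-1-ol | OCC#CCO[Si](C)(C)C(C)(C)C | intermediate
3 | sodium cyclic alkenylalanate of 2 (2,2-bis(2-methoxyethoxy)-3-{[(tert-butyldimethylsilyl)oxy]methyl}-2,5-dihydro-1,2-oxaluminol-2-uide) | [Na+].COCCO[Al-]1(OCCOC)OCC=C1CO[Si](C)(C)C(C)(C)C | intermediate
4 | (Z)-4-[(tert-butyldimethylsilyl)oxy]-3-iodobut-2-en-1-ol | OC/C=C(\I)CO[Si](C)(C)C(C)(C)C | intermediate
5 | (Z)-1-[(tert-butyldimethylsilyl)oxy]-2-iodo-4-[(triethylsilyl)oxy]but-2-ene | CC[Si](CC)(CC)OC/C=C(\I)CO[Si](C)(C)C(C)(C)C | intermediate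
6 | ethynylmagnesium bromide | C#C[Mg]Br | starting material
7 | (E)-3-{[(tert-butyldimethylsilyl)oxy]methyl}-5-[(triethylsilyl)oxy]pent-3-en-1-yne | CC[Si](CC)(CC)OC/C=C(\C#C)CO[Si](C)(C)C(C)(C)C | intermediate
8 | butane-2,3-dione (biacetyl) | CC(=O)C(C)=O | starting material
9 | (3R,6E)-6-{[(tert-butyldimethylsilyl)oxy]methyl}-3-hydroxy-3-methyl-8-[(triethylsilyl)oxy]oct-6-en-4-yn-2-one | CC(=O)[C@](C)(O)C#C/C(CO[Si](C)(C)C(C)(C)C)=C\CO[Si](CC)(CC)CC | intermediate
10 | methyl acrylate | C=CC(=O)OC | starting material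
11 | 2,2-dimethoxyacetaldehyde | COC(OC)C=O | starting material
12 | methyl 3-hydroxy-4,4-dimethoxy-2-methylidenebutanoate (racemic) | COC(=O)C(=C)C(O)C(OC)OC | intermediate
13 | methyl 4,4-dimethoxy-3-[(methanesulfonyl)oxy]-2-methylidenebutanoate (racemic) | COC(=O)C(=C)C(OS(C)(=O)=O)C(OC)OC | intermediate
14 | methyl (2Z)-2-(chloromethyl)-4,4-dimethoxybut-2-enoate | COC(=O)/C(CCl)=C/C(OC)OC | intermediate
15 | methyl (2Z)-2-(chloromethyl)-4-oxobut-2-enoate | COC(=O)/C(CCl)=C/C=O | intermediate
16 | (3R,6E)-6-{[(tert-butyldimethylsilyl)oxy]methyl}-2,3-bis[(diisopinocampheylboranyl)oxy]-3-methyl-8-[(triethylsilyl)oxy]octa-1,6-dien-4-yne (boron enolate of 9, tertiary O also borylated) | C=C(OB([C@@H]1C[C@@H]2C[C@H]([C@H]1C)C2(C)C)[C@@H]1C[C@@H]2C[C@H]([C@H]1C)C2(C)C)[C@](C)(OB([C@@H]1C[C@@H]2C[C@H]([C@H]1C)C2(C)C)[C@@H]1C[C@@H]2C[C@H]([C@H]1C)C2(C)C)C#C/C(CO[Si](C)(C)C(C)(C)C)=C\CO[Si](CC)(CC)CC | intermediate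
17 | methyl (2Z,4R,7R,10E)-10-{[(tert-butyldimethylsilyl)oxy]methyl}-2-(chloromethyl)-4,7-dihydroxy-7-methyl-6-oxo-12-[(triethylsilyl)oxy]dodeca-2,10-dien-8-ynoate | COC(=O)/C(CCl)=C/[C@H](O)CC(=O)[C@](C)(O)C#C/C(CO[Si](C)(C)C(C)(C)C)=C\CO[Si](CC)(CC)CC | intermediate
18 | (E)-but-2-enoyl chloride (crotonyl chloride) | C/C=C/C(Cl)=O | starting material
19 | methyl (2Z,4R,7R,10E)-4-[(2E)-but-2-enoyloxy]-10-{[(tert-butyldimethylsilyl)oxy]methyl}-2-(chloromethyl)-7-hydroxy-7-methyl-6-oxo-12-[(triethylsilyl)oxy]dodeca-2,10-dien-8-ynoate | COC(=O)/C(CCl)=C/[C@H](OC(=O)/C=C/C)CC(=O)[C@](C)(O)C#C/C(CO[Si](C)(C)C(C)(C)C)=C\CO[Si](CC)(CC)CC | intermediate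
20 | methyl (2Z,4R)-4-[(2E)-but-2-enoyloxy]-2-(chloromethyl)-5-[(2R)-5-{(2Z)-1-[(tert-butyldimethylsilyl)oxy]-4-[(triethylsilyl)oxy]but-2-en-2-yl}-2-methyl-3-oxo-2,3-dihydrofuran-2-yl]pent-2-enoate | COC(=O)/C(CCl)=C/[C@H](OC(=O)/C=C/C)C[C@@]1(C)OC(=CC1=O)/C(CO[Si](C)(C)C(C)(C)C)=C\CO[Si](CC)(CC)CC | intermediate
21 | methyl (2Z,4R)-4-[(2E)-but-2-enoyloxy]-2-(chloromethyl)-5-[(2R)-5-{(2Z)-1-[(tert-butyldimethylsilyl)oxy]-4-oxobut-2-en-2-yl}-2-methyl-3-oxo-2,3-dihydrofuran-2-yl]pent-2-enoate | COC(=O)/C(CCl)=C/[C@H](OC(=O)/C=C/C)C[C@@]1(C)OC(=CC1=O)/C(CO[Si](C)(C)C(C)(C)C)=C\C=O | intermediate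
22 | seco hydroxy ester of 23: ten-membered 3,10-epoxy carbocycle with free 6-OH and a methyl 2-propenoate unit on C7 (8-O-crotonyl, 15-O-TBS) | C=C(C(=O)OC)[C@@H]1[C@@H](O)/C=C(/CO[Si](C)(C)C(C)(C)C)C2=CC(=O)[C@@](C)(C[C@H]1OC(=O)/C=C/C)O2 | intermediate
23 | 15-O-tert-butyldimethylsilyl ether of the target, (4Z,6S,7S,8R,10R) | C=C1C(=O)O[C@H]2/C=C(/CO[Si](C)(C)C(C)(C)C)C3=CC(=O)[C@@](C)(C[C@@H](OC(=O)/C=C/C)[C@H]12)O3 | intermediate
24 | CNP0225232.1, (4Z,6S,7S,8R,10R)-8-[(E)-but-2-enoyloxy]-15-hydroxy-1-oxo-3,10-epoxygermacra-2,4,11(13)-trien-12,6-olide | C=C1C(=O)O[C@H]2/C=C(/CO)C3=CC(=O)[C@@](C)(C[C@@H](OC(=O)/C=C/C)[C@H]12)O3 | target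

## Step count

Total: 14 steps. Longest linear sequence: 11 steps (steps 1–5 and 9–14); the aldehyde branch is 3 steps (6–8).

## Steps most likely to fail and fallbacks

The alkynylation of step 5 is the proposed new reaction. Biacetyl may self-condense under Zn(II)/Et3N, the enantioselectivity may be low, or the α-ketol may rearrange. The fallback uses known chemistry and sets out from 7. The Zn(OTf)2/amino-alcohol system, with the (1S,2S) enantiomer of the ligand, is applied to methyl pyruvate, an α-keto ester of the class for which this alkynylation is established, and gives methyl (2R,5E)-5-{[(tert-butyldimethylsilyl)oxy]methyl}-2-hydroxy-2-methyl-7-[(triethylsilyl)oxy]hept-5-en-3-ynoate F1. Treatment with MeNH(OMe)·HCl and i-PrMgCl converts the ester into the Weinreb amide (2R,5E)-5-{[(tert-butyldimethylsilyl)oxy]methyl}-2-hydroxy-N-methoxy-N,2-dimethyl-7-[(triethylsilyl)oxy]hept-5-en-3-ynamide F2. Excess MeMgBr then gives the methyl ketone, and the route is rejoined at 9.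

The aldol of step 9 may suffer from the free tertiary hydroxyl, from modest reagent control with a methyl ketone, or from the sensitivity of aldehyde 15. The fallback replaces the boron enolate by a catalytic Mukaiyama aldol and sets out from 9. TMSOTf/Et3N gives the silyl enol ether that also carries a tertiary TMS ether, (3R,6E)-6-{[(tert-butyldimethylsilyl)oxy]methyl}-3-methyl-8-[(triethylsilyl)oxy]-2,3-bis[(trimethylsilyl)oxy]octa-1,6-dien-4-yne F3. Its addition to 15 under SiCl4 with a chiral bisphosphoramide Lewis-base catalyst (CH2Cl2, −78 °C) gives the 7-O-trimethylsilyl ether of the aldol, methyl (2Z,4R,7R,10E)-10-{[(tert-butyldimethylsilyl)oxy]methyl}-2-(chloromethyl)-4-hydroxy-7-methyl-6-oxo-12-[(triethylsilyl)oxy]-7-[(trimethylsilyl)oxy]dodeca-2,10-dien-8-ynoate F4. Brief treatment with aqueous citric acid in THF at 0 °C removes the tertiary TMS group, and the route is rejoined at 17.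

The macrocyclisation of step 13 may give oligomers, the wrong C6/C7 diastereomer, or a (Z)→(E) isomerised enal that cannot close. The fallback changes the order of ring formation and sets out from 19. Direct Swern oxidation of the primary TES ether gives the acyclic enynal methyl (2Z,4R,7R,10E)-4-[(2E)-but-2-enoyloxy]-10-{[(tert-butyldimethylsilyl)oxy]methyl}-2-(chloromethyl)-7-hydroxy-7-methyl-6,12-dioxododeca-2,10-dien-8-ynoate F5. CrCl2-mediated macro-allylation and lactonisation on this more flexible substrate give the ten-membered enyne lactone that still carries the 1-hydroxy-1-methyl-10-oxo unit, 8-O-crotonyl-15-O-TBS-1-hydroxy-10-oxogermacra-4,11(13)-dien-2-yn-12,6-olide F6. AuCl3 then effects the heterocyclisation/1,2-methyl shift transannularly, and the route is rejoined at 23.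

## Further compounds

F1 | step 5 | methyl (2R,5E)-5-{[(tert-butyldimethylsilyl)oxy]methyl}-2-hydroxy-2-methyl-7-[(triethylsilyl)oxy]hept-5-en-3-ynoate | COC(=O)[C@](C)(O)C#C/C(CO[Si](C)(C)C(C)(C)C)=C\CO[Si](CC)(CC)CC
F2 | step 5 | (2R,5E)-5-{[(tert-butyldimethylsilyl)oxy]methyl}-2-hydroxy-N-methoxy-N,2-dimethyl-7-[(triethylsilyl)oxy]hept-5-en-3-ynamide | CON(C)C(=O)[C@](C)(O)C#C/C(CO[Si](C)(C)C(C)(C)C)=C\CO[Si](CC)(CC)CC
F3 | step 9 | (3R,6E)-6-{[(tert-butyldimethylsilyl)oxy]methyl}-3-methyl-8-[(triethylsilyl)oxy]-2,3-bis[(trimethylsilyl)oxy]octa-1,6-dien-4-yne | C=C(O[Si](C)(C)C)[C@](C)(O[Si](C)(C)C)C#C/C(CO[Si](C)(C)C(C)(C)C)=C\CO[Si](CC)(CC)CC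
F4 | step 9 | methyl (2Z,4R,7R,10E)-10-{[(tert-butyldimethylsilyl)oxy]methyl}-2-(chloromethyl)-4-hydroxy-7-methyl-6-oxo-12-[(triethylsilyl)oxy]-7-[(trimethylsilyl)oxy]dodeca-2,10-dien-8-ynoate | COC(=O)/C(CCl)=C/[C@H](O)CC(=O)[C@](C)(O[Si](C)(C)C)C#C/C(CO[Si](C)(C)C(C)(C)C)=C\CO[Si](CC)(CC)CC
F5 | step 13 | methyl (2Z,4R,7R,10E)-4-[(2E)-but-2-enoyloxy]-10-{[(tert-butyldimethylsilyl)oxy]methyl}-2-(chloromethyl)-7-hydroxy-7-methyl-6,12-dioxododeca-2,10-dien-8-ynoate | COC(=O)/C(CCl)=C/[C@H](OC(=O)/C=C/C)CC(=O)[C@](C)(O)C#C/C(CO[Si](C)(C)C(C)(C)C)=C\C=O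
F6 | step 13 | 8-O-crotonyl-15-O-TBS-1-hydroxy-10-oxogermacra-4,11(13)-dien-2-yn-12,6-olide (ten-membered enyne lactone, 1R,6S,7S,8R) | C=C1C(=O)O[C@H]2/C=C(/CO[Si](C)(C)C(C)(C)C)C#C[C@@](C)(O)C(=O)C[C@@H](OC(=O)/C=C/C)[C@H]12
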